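**Plan**

- Retrosynthesis opens the aromatic chromone (primed locants) at O1'–C2' to an ortho-oxygenated aryl ynone. Its carbonyl carbon C4' lies between arene carbon C4a' and the C3'–C2' unit that carries the phenethyl chain, so it is cut at C4a'–C4' and C4'–C3' into an aryl iodide, CO and 4-phenylbut-1-yne.
- The aryl iodide is traced back through the C–I bond (iodination) and the C6'–O aryl ether bond (C–O cross-coupling) to the C5 alcohol of a protected tetrahydrochromone and a resorcinol-derived aryl bromide.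
- The pyranone of the tetrahydrochromone is cut at C4–C4a and O1–C8a (acylketene plus cyclic enol ether), and the carbocycle at C4a=C8a (enol ether ring-closing metathesis of a D-galacturonate-derived diene).
- Forward order of ring formation: carbocycle (step 9), pyranone of the tetrahydrochromone (step 11), ether link (step 14), carbonylative attachment of the last chain (step 16), aromatic pyranone (step 18).
- Stereochemistry: C5, C6, C7 and C8 are C2, C3, C4 and C5 of D-galactose (C1 becomes C4a, C6 becomes C8a). No stereocentre is created or inverted anywhere; all four are carried through.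

Key step: step 16

Remark: in every tetrahydrochromone of the route O5 and O8 lie on one face of the carbocycle and O6 and O7 on the other, with the absolute configuration of the target; lactol 7 is taken as an anomeric mixture and enaminone 24 as the E isomer, neither of which affects the outcome.

**Route**

Step 1
Reactants: 1 phenyl 1-thio-β-D-galactopyranoside
Product: 2 phenyl 3,4-O-isopropylidene-6-O-(2-methoxypropan-2-yl)-1-thio-β-D-galactopyranoside
Conditions: Me2C(OMe)2 (excess), camphorsulfonic acid (cat.), acetone, rt; Et3N quench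
Reagents that add atoms: 2,2-dimethoxypropane, COC(C)(C)OC
Why: Acid-catalysed transacetalisation under kinetic control should close the dioxolane on the cis-3,4-diol and cap the primary 6-OH as a mixed acetal, a known outcome for β-galactopyranosides that leaves only 2-OH free.

Step 2
Reactants: 2 phenyl 3,4-O-isopropylidene-6-O-(2-methoxypropan-2-yl)-1-thio-β-D-galactopyranoside
Product: 4 phenyl 3,4-O-isopropylidene-2-O-(4-methoxybenzyl)-1-thio-β-D-galactopyranoside, via mixed-acetal PMB ether 3 (not isolated)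
Conditions: NaH, 4-methoxybenzyl chloride, n-Bu4NI (cat.), DMF, 0 °C to rt; then 50% aq. AcOH, THF, rt
Reagents that add atoms: 4-methoxybenzyl chloride, COc1ccc(CCl)cc1
Why: Williamson etherification of the single free hydroxyl, followed by selective hydrolysis of the acyclic mixed acetal, which cleaves far faster than the dioxolane in dilute acetic acid.

Step 3
Reactants: 4 phenyl 3,4-O-isopropylidene-2-O-(4-methoxybenzyl)-1-thio-β-D-galactopyranoside
Product: 5 phenyl 3,4-O-isopropylidene-2-O-(4-methoxybenzyl)-1-thio-β-D-galactopyranosiduronic acid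
Conditions: TEMPO (0.2 equiv), PhI(OAc)2 (2.5 equiv), CH2Cl2/H2O (2:1), rt
Reagents that add atoms: water, O
Why: TEMPO/PhI(OAc)2 oxidation takes a primary alcohol to the carboxylic acid through the aldehyde hydrate and is known to leave thioglycoside sulfur, PMB ethers and acetonides untouched.

Step 4
Reactants: 5 phenyl 3,4-O-isopropylidene-2-O-(4-methoxybenzyl)-1-thio-β-D-galactopyranosiduronic acid
Product: 6 methyl (phenyl 3,4-O-isopropylidene-2-O-(4-methoxybenzyl)-1-thio-β-D-galactopyranosid)uronate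
Conditions: MeI, KHCO3, DMF, rt
Reagents that add atoms: iodomethane, CI
Why: SN2 O-alkylation of the carboxylate with a weak base that should not trigger β-elimination of the uronate.

Step 5
Reactants: 6 methyl (phenyl 3,4-O-isopropylidene-2-O-(4-methoxybenzyl)-1-thio-β-D-galactopyranosid)uronate
Product: 7 methyl 3,4-O-isopropylidene-2-O-(4-methoxybenzyl)-D-galactopyranuronate (lactol)
Conditions: NBS (2 equiv), acetone/H2O (9:1), 0 °C, dark; aq. Na2S2O3 quench
Reagents that add atoms: water, O
Why: NBS-promoted thioglycoside hydrolysis, in which S-bromination turns the thiophenyl group into a leaving group and water captures the oxocarbenium ion.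

Step 6
Reactants: 7 methyl 3,4-O-isopropylidene-2-O-(4-methoxybenzyl)-D-galactopyranuronate
Product: 8 methyl 6,7-dideoxy-3,4-O-isopropylidene-5-O-(4-methoxybenzyl)-L-galacto-hept-6-enonate [(2S,3S,4R,5S); 2-OH free]
Conditions: Ph3PCH3Br (3 equiv), KN(SiMe3)2 (2.8 equiv), THF, −78 °C; add 7; −78 to 0 °C
Reagents that add atoms: methyltriphenylphosphonium bromide, C[P+](c1ccccc1)(c1ccccc1)c1ccccc1.[Br-]
Why: Wittig methylenation of the open-chain aldehyde in equilibrium with the lactolate should give the terminal alkene and free the former ring oxygen; the lactol proton is removed first, and the resulting alkoxide next to the ester protects that α-position from further deprotonation at low temperature.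

Step 7
Reactants: 8 methyl 6,7-dideoxy-3,4-O-isopropylidene-5-O-(4-methoxybenzyl)-L-galacto-hept-6-enonate
Product: 9 methyl 2-O-(tert-butyldimethylsilyl)-6,7-dideoxy-3,4-O-isopropylidene-5-O-(4-methoxybenzyl)-L-galacto-hept-6-enonate
Conditions: TBSOTf, 2,6-lutidine, CH2Cl2, −78 to 0 °C
Reagents that add atoms: tert-butyldimethylsilyl triflate, CC(C)(C)[Si](C)(C)OS(=O)(=O)C(F)(F)F
Why: Standard silylation of a hindered α-hydroxy ester with a silyl triflate and a non-nucleophilic base.

Step 8
Reactants: 9 methyl 2-O-(tert-butyldimethylsilyl)-6,7-dideoxy-3,4-O-isopropylidene-5-O-(4-methoxybenzyl)-L-galacto-hept-6-enonate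
Product: 10 enol ether diene (the ester C=O of 9 replaced by C=CH2: 3-OTBS, 4,5-O-isopropylidene, 6-OPMB 2-methoxyocta-1,7-diene; stereocentres as in 9)
Conditions: Cp2TiMe2 (3 equiv), toluene, 70 °C, dark
Reagents that add atoms: dimethyltitanocene Cp2TiMe2, C[Ti](C)(C1C=CC=C1)C1C=CC=C1
Why: Petasis methylenation, in which Cp2TiMe2 loses methane to give Cp2Ti=CH2 and this converts the ester carbonyl into the 1-methoxyvinyl group through an oxatitanacyclobutane, without base and without engaging the terminal alkene.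

Step 9
Reactants: 10 enol ether diene
Product: 11 (3S,4R,5R,6S)-6-(tert-butyldimethylsilyloxy)-4,5-(isopropylidenedioxy)-1-methoxy-3-(4-methoxybenzyloxy)cyclohex-1-ene
Conditions: second-generation Grubbs catalyst RuCl2(H2IMes)(PCy3)(=CHPh) (10 mol%), toluene (0.005 M), 80 °C, argon sparge; filtration through Et3N-deactivated silica
Reagents that add atoms: none
Why: Ring-closing metathesis between the monosubstituted alkene and the 2-alkoxy-1-alkene is a known route to 1-alkoxycycloalkenes, and the cis-dioxolane holds both chain ends on one side so that the six-membered ring (C4a=C8a) should close readily.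

Step 10
Reactants: 12 2,2,6-trimethyl-4H-1,3-dioxin-4-one
Product: 13 2,2-dimethyl-6-(2-phenylethyl)-4H-1,3-dioxin-4-one
Conditions: LiN(i-Pr)2, THF, −78 °C; then BnBr, HMPA, −78 to −40 °C
Reagents that add atoms: benzyl bromide, BrCc1ccccc1
Why: γ-Alkylation of the lithium dienolate of the dioxinone with a benzylic halide, known to occur at the 6-methyl group in the presence of HMPA.

Step 11
Reactants: 11 cyclic enol ether; 13 2,2-dimethyl-6-(2-phenylethyl)-4H-1,3-dioxin-4-one
Product: 16 (5S,6R,7R,8S)-8-(tert-butyldimethylsilyloxy)-6,7-(isopropylidenedioxy)-5-(4-methoxybenzyloxy)-2-(2-phenylethyl)-5,6,7,8-tetrahydro-4H-chromen-4-one, via acylketene 14 (not isolated), via methoxy cycloadduct 15 (not isolated)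
Conditions: toluene, 110 °C, 13 (3 equiv) added slowly; then TsOH·H2O (10 mol%), rt
Reagents that add atoms: none
Why: Thermal retro-[4+2] of 13 releases acetone and acylketene 14, which adds to the electron-rich enol ether in a hetero-Diels–Alder reaction (nucleophilic C4a to the ketene carbon, acyl oxygen to C8a), and acid-catalysed loss of methanol from 15 gives the 4-pyranone, a known dioxinone-to-pyranone annulation.

Step 12
Reactants: 16 PMB-protected tetrahydrochromone
Product: 17 (5S,6R,7R,8S)-8-(tert-butyldimethylsilyloxy)-5-hydroxy-6,7-(isopropylidenedioxy)-2-(2-phenylethyl)-5,6,7,8-tetrahydro-4H-chromen-4-one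
Conditions: DDQ (1.5 equiv), CH2Cl2/pH 7 phosphate buffer (10:1), 0 °C to rt
Reagents that add atoms: none
Why: Oxidative PMB cleavage with DDQ through the benzylic oxocarbenium ion and its hemiacetal; the silyl ether, acetonide and pyranone are inert under buffered conditions.

Step 13
Reactants: 18 4-bromoresorcinol
Product: 19 1-bromo-2,4-bis(methoxymethoxy)benzene
Conditions: MOMCl (2.5 equiv), i-Pr2NEt (3 equiv), CH2Cl2, 0 °C to rt
Reagents that add atoms: chloromethyl methyl ether, COCCl
Why: Double O-alkylation of both phenols with MOMCl and a hindered amine base, so no regioselectivity between the two hydroxyls is needed.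

Step 14
Reactants: 17 C5 alcohol; 19 1-bromo-2,4-bis(methoxymethoxy)benzene (1.5 equiv)
Product: 20 (5S,6R,7R,8S)-5-[2,4-bis(methoxymethoxy)phenoxy]-8-(tert-butyldimethylsilyloxy)-6,7-(isopropylidenedioxy)-2-(2-phenylethyl)-5,6,7,8-tetrahydro-4H-chromen-4-one
Conditions: Pd2(dba)3 (2.5 mol%), RockPhos (6 mol%), Cs2CO3 (1.5 equiv), toluene, 90 °C
Reagents that add atoms: none
Why: Palladium-catalysed C–O cross-coupling (Buchwald–Hartwig etherification) of a secondary alcohol with an aryl bromide; the bulky biaryl phosphine and the ortho MOM ether should speed C–O reductive elimination relative to β-hydride elimination, and C5 keeps its configuration because the C5–O bond is not broken.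

Step 15
Reactants: 20 aryl ether
Product: 21 (5S,6R,7R,8S)-5-[5-iodo-2,4-bis(methoxymethoxy)phenoxy]-8-(tert-butyldimethylsilyloxy)-6,7-(isopropylidenedioxy)-2-(2-phenylethyl)-5,6,7,8-tetrahydro-4H-chromen-4-one
Conditions: NIS (1.1 equiv), MeCN, 0 °C to rt, dark
Reagents that add atoms: N-iodosuccinimide, O=C1CCC(=O)N1I
Why: Electrophilic aromatic iodination at the one ring position that is para to one MOM ether, ortho to the other and sterically open (the future C4a'); the pyranone C3–H is far less nucleophilic.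

Step 16
Reactants: 21 aryl iodide; 22 4-phenylbut-1-yne (1.5 equiv)
Product: 23 (5S,6R,7R,8S)-5-[2,4-bis(methoxymethoxy)-5-(5-phenylpent-2-ynoyl)phenoxy]-8-(tert-butyldimethylsilyloxy)-6,7-(isopropylidenedioxy)-2-(2-phenylethyl)-5,6,7,8-tetrahydro-4H-chromen-4-one
Conditions: PdCl2(PPh3)2 (5 mol%), Et3N (3 equiv), CO (1 atm, balloon), THF/H2O (4:1), rt to 40 °C, no copper salt
Reagents that add atoms: carbon monoxide, [C-]#[O+]
Why: The divalent palladium precatalyst is reduced in the flask to zerovalent palladium, which inserts into the C4a'–I bond; CO insertion gives an aroylpalladium iodide, amine-assisted transfer of the alkynyl group of 22 follows, and reductive elimination forms the C4a'–C4' and C4'–C3' bonds of the ynone. The closest known reaction type is the copper-free carbonylative Sonogashira coupling of ortho-alkoxy aryl iodides with terminal alkynes to aryl alkynyl ketones. No ring closes and no stereocentre is created, and the C5–C8 stereotetrad is a spectator. The selectivity needed is carbonylative over direct alkynylation: the electron-rich arylpalladium species flanked by the ortho MOM ether should insert CO quickly, CO is kept in excess, and no copper acetylide is present to intercept the arylpalladium intermediate before insertion. The C–I bond is the only site of oxidative addition, and the pyranone, silyl ether, acetals and aryl ether are inert to the weak amine base at this temperature.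

Step 17
Reactants: 23 aryl ynone
Product: 24 (E)-enaminone: (5S,6R,7R,8S)-5-{5-[3-(diethylamino)-5-phenylpent-2-enoyl]-2,4-bis(methoxymethoxy)phenoxy}-8-(tert-butyldimethylsilyloxy)-6,7-(isopropylidenedioxy)-2-(2-phenylethyl)-5,6,7,8-tetrahydro-4H-chromen-4-one
Conditions: Et2NH (5 equiv), EtOH, rt
Reagents that add atoms: diethylamine, CCNCC
Why: Aza-Michael addition of a secondary amine to the ynone gives the vinylogous amide, which fixes the β-carbon as the electrophilic site so that the later ring closure can only be 6-endo.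

Step 18
Reactants: 24 enaminone
Product: 25 (5S,6S,7R,8S)-6,7,8-trihydroxy-5-{[7-hydroxy-4-oxo-2-(2-phenylethyl)-4H-chromen-6-yl]oxy}-2-(2-phenylethyl)-5,6,7,8-tetrahydro-4H-chromen-4-one (target)
Conditions: HCl (2 M in MeOH), 0 °C to rt
Reagents that add atoms: none
Why: Methanolic HCl should remove both MOM ethers, the silyl ether and the acetonide by transacetalisation and solvolysis, and the freed C8a' phenol should displace diethylamine from the protonated enaminone (addition–elimination, 6-endo) to close the aromatic pyranone, a known acid-mediated chromone synthesis from ortho-hydroxyaryl enaminones; dilute acid at room temperature is chosen to spare the C5 aryl ether.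

**Compound list**

1 | phenyl 1-thio-β-D-galactopyranoside | OC[C@H]1O[C@@H](Sc2ccccc2)[C@H](O)[C@@H](O)[C@H]1O | starting material
2 | phenyl 3,4-O-isopropylidene-6-O-(2-methoxypropan-2-yl)-1-thio-β-D-galactopyranoside | COC(C)(C)OC[C@H]1O[C@@H](Sc2ccccc2)[C@H](O)[C@@H](OC2(C)C)[C@H]1O2 | intermediate
3 | phenyl 3,4-O-isopropylidene-2-O-(4-methoxybenzyl)-6-O-(2-methoxypropan-2-yl)-1-thio-β-D-galactopyranoside | COC(C)(C)OC[C@H]1O[C@@H](Sc2ccccc2)[C@H](OCc2ccc(OC)cc2)[C@@H](OC2(C)C)[C@H]1O2 | intermediate (not isolated)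
4 | phenyl 3,4-O-isopropylidene-2-O-(4-methoxybenzyl)-1-thio-β-D-galactopyranoside | OC[C@H]1O[C@@H](Sc2ccccc2)[C@H](OCc2ccc(OC)cc2)[C@@H](OC2(C)C)[C@H]1O2 | intermediate
5 | phenyl 3,4-O-isopropylidene-2-O-(4-methoxybenzyl)-1-thio-β-D-galactopyranosiduronic acid | OC(=O)[C@H]1O[C@@H](Sc2ccccc2)[C@H](OCc2ccc(OC)cc2)[C@@H](OC2(C)C)[C@H]1O2 | intermediate
6 | methyl (phenyl 3,4-O-isopropylidene-2-O-(4-methoxybenzyl)-1-thio-β-D-galactopyranosid)uronate | COC(=O)[C@H]1O[C@@H](Sc2ccccc2)[C@H](OCc2ccc(OC)cc2)[C@@H](OC2(C)C)[C@H]1O2 | intermediate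
7 | methyl 3,4-O-isopropylidene-2-O-(4-methoxybenzyl)-D-galactopyranuronate (lactol, anomeric mixture) | COC(=O)[C@H]1OC(O)[C@H](OCc2ccc(OC)cc2)[C@@H](OC2(C)C)[C@H]1O2 | intermediate
8 | methyl 6,7-dideoxy-3,4-O-isopropylidene-5-O-(4-methoxybenzyl)-L-galacto-hept-6-enonate | C=C[C@H](OCc1ccc(OC)cc1)[C@@H](OC1(C)C)[C@@H](O1)[C@H](O)C(=O)OC | intermediate
9 | methyl 2-O-(tert-butyldimethylsilyl)-6,7-dideoxy-3,4-O-isopropylidene-5-O-(4-methoxybenzyl)-L-galacto-hept-6-enonate | C=C[C@H](OCc1ccc(OC)cc1)[C@@H](OC1(C)C)[C@@H](O1)[C@H](O[Si](C)(C)C(C)(C)C)C(=O)OC | intermediate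
10 | 3-(tert-butyldimethylsilyloxy)-4,5-(isopropylidenedioxy)-2-methoxy-6-(4-methoxybenzyloxy)octa-1,7-diene (stereocentres as in 9) | C=C[C@H](OCc1ccc(OC)cc1)[C@@H](OC1(C)C)[C@@H](O1)[C@H](O[Si](C)(C)C(C)(C)C)C(=C)OC | intermediate
11 | (3S,4R,5R,6S)-6-(tert-butyldimethylsilyloxy)-4,5-(isopropylidenedioxy)-1-methoxy-3-(4-methoxybenzyloxy)cyclohex-1-ene | COC1=C[C@H](OCc2ccc(OC)cc2)[C@@H](OC2(C)C)[C@@H](O2)[C@@H]1O[Si](C)(C)C(C)(C)C | intermediate
12 | 2,2,6-trimethyl-4H-1,3-dioxin-4-one | CC1=CC(=O)OC(C)(C)O1 | starting material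
13 | 2,2-dimethyl-6-(2-phenylethyl)-4H-1,3-dioxin-4-one | O=C1C=C(CCc2ccccc2)OC(C)(C)O1 | intermediate
14 | 3-oxo-5-phenylpent-1-en-1-one (acylketene) | O=C=CC(=O)CCc1ccccc1 | intermediate (not isolated)
15 | 8-(tert-butyldimethylsilyloxy)-6,7-(isopropylidenedioxy)-8a-methoxy-5-(4-methoxybenzyloxy)-2-(2-phenylethyl)-4a,5,6,7,8,8a-hexahydro-4H-chromen-4-one (C5–C8 as in 16; C4a and C8a undefined) | O=C1C=C(CCc2ccccc2)OC2(OC)C1[C@H](OCc1ccc(OC)cc1)[C@@H](OC1(C)C)[C@@H](O1)[C@@H]2O[Si](C)(C)C(C)(C)C | intermediate (not isolated)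
16 | (5S,6R,7R,8S)-8-(tert-butyldimethylsilyloxy)-6,7-(isopropylidenedioxy)-5-(4-methoxybenzyloxy)-2-(2-phenylethyl)-5,6,7,8-tetrahydro-4H-chromen-4-one | O=c1cc(CCc2ccccc2)oc2c1[C@H](OCc1ccc(OC)cc1)[C@@H](OC1(C)C)[C@@H](O1)[C@@H]2O[Si](C)(C)C(C)(C)C | intermediate
17 | (5S,6R,7R,8S)-8-(tert-butyldimethylsilyloxy)-5-hydroxy-6,7-(isopropylidenedioxy)-2-(2-phenylethyl)-5,6,7,8-tetrahydro-4H-chromen-4-one | O=c1cc(CCc2ccccc2)oc2c1[C@H](O)[C@@H](OC1(C)C)[C@@H](O1)[C@@H]2O[Si](C)(C)C(C)(C)C | intermediate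
18 | 4-bromoresorcinol | Oc1ccc(Br)c(O)c1 | starting material
19 | 1-bromo-2,4-bis(methoxymethoxy)benzene | COCOc1ccc(Br)c(OCOC)c1 | intermediate
20 | (5S,6R,7R,8S)-5-[2,4-bis(methoxymethoxy)phenoxy]-8-(tert-butyldimethylsilyloxy)-6,7-(isopropylidenedioxy)-2-(2-phenylethyl)-5,6,7,8-tetrahydro-4H-chromen-4-one | O=c1cc(CCc2ccccc2)oc2c1[C@H](Oc1ccc(OCOC)cc1OCOC)[C@@H](OC1(C)C)[C@@H](O1)[C@@H]2O[Si](C)(C)C(C)(C)C | intermediate
21 | (5S,6R,7R,8S)-5-[5-iodo-2,4-bis(methoxymethoxy)phenoxy]-8-(tert-butyldimethylsilyloxy)-6,7-(isopropylidenedioxy)-2-(2-phenylethyl)-5,6,7,8-tetrahydro-4H-chromen-4-one | O=c1cc(CCc2ccccc2)oc2c1[C@H](Oc1cc(I)c(OCOC)cc1OCOC)[C@@H](OC1(C)C)[C@@H](O1)[C@@H]2O[Si](C)(C)C(C)(C)C | intermediate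
22 | 4-phenylbut-1-yne | C#CCCc1ccccc1 | starting material
23 | (5S,6R,7R,8S)-5-[2,4-bis(methoxymethoxy)-5-(5-phenylpent-2-ynoyl)phenoxy]-8-(tert-butyldimethylsilyloxy)-6,7-(isopropylidenedioxy)-2-(2-phenylethyl)-5,6,7,8-tetrahydro-4H-chromen-4-one | O=c1cc(CCc2ccccc2)oc2c1[C@H](Oc1cc(C(=O)C#CCCc3ccccc3)c(OCOC)cc1OCOC)[C@@H](OC1(C)C)[C@@H](O1)[C@@H]2O[Si](C)(C)C(C)(C)C | intermediate
24 | (5S,6R,7R,8S)-5-{5-[(E)-3-(diethylamino)-5-phenylpent-2-enoyl]-2,4-bis(methoxymethoxy)phenoxy}-8-(tert-butyldimethylsilyloxy)-6,7-(isopropylidenedioxy)-2-(2-phenylethyl)-5,6,7,8-tetrahydro-4H-chromen-4-one | O=c1cc(CCc2ccccc2)oc2c1[C@H](Oc1cc(C(=O)/C=C(\CCc3ccccc3)N(CC)CC)c(OCOC)cc1OCOC)[C@@H](OC1(C)C)[C@@H](O1)[C@@H]2O[Si](C)(C)C(C)(C)C | intermediate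
25 | (5S,6S,7R,8S)-6,7,8-trihydroxy-5-{[7-hydroxy-4-oxo-2-(2-phenylethyl)-4H-chromen-6-yl]oxy}-2-(2-phenylethyl)-5,6,7,8-tetrahydro-4H-chromen-4-one | O=c1cc(CCc2ccccc2)oc2c1[C@H](Oc1cc3c(=O)cc(CCc4ccccc4)oc3cc1O)[C@@H](O)[C@@H](O)[C@@H]2O | target

**Step count and risks**

Total step count: 18. Longest linear sequence: 16 (steps 1–9, 11, 12, 14–18, from compound 1).

Steps most likely to fail:

1. Step 11. Dimerisation of the acylketene may outrun its cycloaddition to the hindered, inductively deactivated enol ether, or trace acid may hydrolyse the enol ether before it reacts, so that little pyranone forms.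
   Fallback, setting out from 11 and returning at 16: deliberate hydrolysis of the enol ether (oxalic acid, wet THF, 0 °C) would give the cyclohexanone F1. Its kinetic lithium enolate on the methylene side (LiN(SiMe3)2, THF, −78 °C) would be added to 5-phenylpent-2-ynal F2 (from 22 with n-BuLi, then DMF) to give the aldol adduct F3. Dess–Martin periodinane would oxidise this to the 2-alkynoyl cyclohexanone F4, and 6-endo addition of its enol oxygen to the ynone (Et2NH, EtOH) would close the pyranone of 16.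

2. Step 14. β-Hydride elimination from the palladium alkoxide of the hindered C5 alcohol (oxidising C5 and reducing the arene) may outrun C–O reductive elimination at the electron-rich aryl group.
   Fallback, setting out from 17 and returning at 20: the potassium alkoxide of 17 (KN(SiMe3)2, THF/DMF, 0 °C to rt) would displace fluoride from 4-fluoro-3-(methoxymethoxy)benzaldehyde F5 (from 4-fluoro-3-hydroxybenzaldehyde and MOMCl) by SNAr to give the aryl ether aldehyde F6. Baeyer–Villiger oxidation (mCPBA, NaHCO3, CH2Cl2) would give the aryl formate F7, methanolysis (K2CO3, MeOH) the phenol F8, and MOMCl/i-Pr2NEt would convert this into 20.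

3. Step 6. The basic ylide may deprotonate the carbon next to the ester (epimerisation or β-elimination of the neighbouring acetonide oxygen) or attack the ester before the lactol opens.
   Fallback, setting out from 4 and returning at 9: with C6 still at the alcohol level, NBS hydrolysis of 4 would give the lactol F9 and Wittig methylenation (Ph3PCH3Br, KN(SiMe3)2, excess) the diol F10. TBSOTf/2,6-lutidine would give the bis-silyl ether F11, and HF·pyridine (THF/pyridine, 0 °C) would free only the primary alcohol F12. TEMPO/PhI(OAc)2 would oxidise it to the acid F13, and MeI/KHCO3 would give ester 9.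

**Further compounds**

F1 | step 11 | 2-(tert-butyldimethylsilyloxy)-3,4-(isopropylidenedioxy)-5-(4-methoxybenzyloxy)cyclohexan-1-one (stereocentres as in 11) | O=C1C[C@H](OCc2ccc(OC)cc2)[C@@H](OC2(C)C)[C@@H](O2)[C@@H]1O[Si](C)(C)C(C)(C)C
F2 | step 11 | 5-phenylpent-2-ynal | O=CC#CCCc1ccccc1
F3 | step 11 | aldol adduct: 6-(1-hydroxy-5-phenylpent-2-ynyl) derivative of F1 (two new centres undefined) | O=C1C(C(O)C#CCCc2ccccc2)[C@H](OCc2ccc(OC)cc2)[C@@H](OC2(C)C)[C@@H](O2)[C@@H]1O[Si](C)(C)C(C)(C)C
F4 | step 11 | 6-(5-phenylpent-2-ynoyl) derivative of F1 (enolised diketone, drawn as the diketo form) | O=C1C(C(=O)C#CCCc2ccccc2)[C@H](OCc2ccc(OC)cc2)[C@@H](OC2(C)C)[C@@H](O2)[C@@H]1O[Si](C)(C)C(C)(C)C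
F5 | step 14 | 4-fluoro-3-(methoxymethoxy)benzaldehyde | COCOc1cc(C=O)ccc1F
F6 | step 14 | 5-[4-formyl-2-(methoxymethoxy)phenoxy] analogue of 20 | O=c1cc(CCc2ccccc2)oc2c1[C@H](Oc1ccc(C=O)cc1OCOC)[C@@H](OC1(C)C)[C@@H](O1)[C@@H]2O[Si](C)(C)C(C)(C)C
F7 | step 14 | 5-[4-(formyloxy)-2-(methoxymethoxy)phenoxy] analogue of 20 | O=c1cc(CCc2ccccc2)oc2c1[C@H](Oc1ccc(OC=O)cc1OCOC)[C@@H](OC1(C)C)[C@@H](O1)[C@@H]2O[Si](C)(C)C(C)(C)C
F8 | step 14 | 5-[4-hydroxy-2-(methoxymethoxy)phenoxy] analogue of 20 | O=c1cc(CCc2ccccc2)oc2c1[C@H](Oc1ccc(O)cc1OCOC)[C@@H](OC1(C)C)[C@@H](O1)[C@@H]2O[Si](C)(C)C(C)(C)C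
F9 | step 6 | 3,4-O-isopropylidene-2-O-(4-methoxybenzyl)-D-galactopyranose (anomeric mixture) | OC[C@H]1OC(O)[C@H](OCc2ccc(OC)cc2)[C@@H](OC2(C)C)[C@H]1O2
F10 | step 6 | 1,2-dideoxy-4,5-O-isopropylidene-3-O-(4-methoxybenzyl)-D-galacto-hept-1-enitol | C=C[C@H](OCc1ccc(OC)cc1)[C@@H](OC1(C)C)[C@@H](O1)[C@H](O)CO
F11 | step 6 | 6,7-bis-O-(tert-butyldimethylsilyl) derivative of F10 | C=C[C@H](OCc1ccc(OC)cc1)[C@@H](OC1(C)C)[C@@H](O1)[C@H](O[Si](C)(C)C(C)(C)C)CO[Si](C)(C)C(C)(C)C
F12 | step 6 | 6-O-(tert-butyldimethylsilyl) derivative of F10 (primary alcohol free) | C=C[C@H](OCc1ccc(OC)cc1)[C@@H](OC1(C)C)[C@@H](O1)[C@H](O[Si](C)(C)C(C)(C)C)CO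
F13 | step 6 | 2-O-(tert-butyldimethylsilyl)-6,7-dideoxy-3,4-O-isopropylidene-5-O-(4-methoxybenzyl)-L-galacto-hept-6-enonic acid | C=C[C@H](OCc1ccc(OC)cc1)[C@@H](OC1(C)C)[C@@H](O1)[C@H](O[Si](C)(C)C(C)(C)C)C(=O)O
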